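The benzofuran carbon C3, which carries the formyl group, sits between C3a of ring A and C2, the carbon bonded to ring B and to O1. If C3 is taken out together with its carbonyl carbon, what remains is an ortho-hydroxy diaryl ketone. In the forward sense, acid-promoted insertion of ethyl diazoacetate into that ketone should create C2–C3, move ring A onto C3 (C3–C3a) and let the phenol close the furan (O1–C2) in a single operation, giving the 3-carboxylate. The precursor is (5-allyl-2-hydroxy-3-methoxyphenyl)[3,4-bis(benzyloxy)-5-methoxyphenyl]methanone, made from eugenol and a brominated catechol ether; allyl and ester are adjusted afterwards.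

Key step: step 8

Remark: ring B is kept as its bis(benzyl ether), because the later hydride and MnO2 steps need an ether-protected catechol and the central benzyloxy group, flanked by two oxygens, lies out of the ring plane and should make ring B a poor migrating group. 5-Bromo-2-hydroxy-3-methoxybenzaldehyde is taken as commercial, so the bromine of ring B sits para to the central oxygen without relying on a bromination.

Step 1
Reactants: 1 eugenol (4-allyl-2-methoxyphenol)
Product: 2 5-allyl-2-hydroxy-3-methoxybenzaldehyde
Conditions: hexamethylenetetramine, AcOH, 110 °C; then aq. HCl, 90 °C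
Reagents that add atoms: hexamethylenetetramine, C1N2CN3CN1CN(C2)C3; water, O
Why: Duff ortho-formylation (aminomethylation by protonated hexamethylenetetramine, hydride transfer, hydrolysis) should go only to the one free position ortho to the hydroxyl, since the para position carries the allyl group.

Step 2
Reactants: 2 5-allyl-2-hydroxy-3-methoxybenzaldehyde
Product: 3 5-allyl-3-methoxy-2-(methoxymethoxy)benzaldehyde
Conditions: MOMCl, i-Pr2NEt, CH2Cl2, 0 °C → rt
Reagents that add atoms: chloromethyl methyl ether, COCCl
Why: O-alkylation of the phenol with an α-chloro ether masks the acidic hydroxyl as an acetal that tolerates the aryllithium and MnO2 and is later removed by dilute acid.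

Step 3
Reactants: 4 5-bromo-2-hydroxy-3-methoxybenzaldehyde
Product: 6 5-bromo-3-methoxybenzene-1,2-diol, via aryl formate 5 (not isolated)
Conditions: H2O2 (30%), aq. NaOH, 0 °C → rt, N2; then aq. HCl
Reagents that add atoms: hydrogen peroxide, OO
Why: Dakin oxidation, in which hydroperoxide adds to the aldehyde, the electron-rich ortho-hydroxyaryl group migrates to oxygen and the formate is hydrolysed in the same flask, places the second catechol oxygen at the former formyl carbon with no regiochemical question.

Step 4
Reactants: 6 5-bromo-3-methoxybenzene-1,2-diol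
Product: 7 5-bromo-1,2-bis(benzyloxy)-3-methoxybenzene
Conditions: BnBr, K2CO3, DMF, 50 °C, N2
Reagents that add atoms: benzyl bromide, BrCc1ccccc1
Why: Double Williamson etherification gives benzyl ethers that survive organolithium, acid, hydride and MnO2 and can be removed last.

Step 5
Reactants: 7 5-bromo-1,2-bis(benzyloxy)-3-methoxybenzene; 3 5-allyl-3-methoxy-2-(methoxymethoxy)benzaldehyde
Product: 9 (5-allyl-3-methoxy-2-(methoxymethoxy)phenyl)[3,4-bis(benzyloxy)-5-methoxyphenyl]methanol (racemic), via aryllithium 8 (not isolated)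
Conditions: n-BuLi, THF, −78 °C; then 3, −78 → 0 °C; then H2O
Reagents that add atoms: none
Why: Bromine–lithium exchange is fast at −78 °C and the aryllithium adds 1,2 to the aldehyde; the carbinol stereocentre forms as a racemate, which does not matter because step 6 removes it.

Step 6
Reactants: 9 (5-allyl-3-methoxy-2-(methoxymethoxy)phenyl)[3,4-bis(benzyloxy)-5-methoxyphenyl]methanol
Product: 10 (5-allyl-3-methoxy-2-(methoxymethoxy)phenyl)[3,4-bis(benzyloxy)-5-methoxyphenyl]methanone
Conditions: MnO2 (activated, excess), CH2Cl2, rt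
Reagents that add atoms: none
Why: MnO2 oxidation of a doubly benzylic alcohol gives the diaryl ketone, while the isolated terminal alkene and the ethers are inert.

Step 7
Reactants: 10 (5-allyl-3-methoxy-2-(methoxymethoxy)phenyl)[3,4-bis(benzyloxy)-5-methoxyphenyl]methanone
Product: 11 (5-allyl-2-hydroxy-3-methoxyphenyl)[3,4-bis(benzyloxy)-5-methoxyphenyl]methanone
Conditions: conc. HCl (cat.), MeOH, 50 °C
Reagents that add atoms: none
Why: Acid-catalysed acetal exchange with methanol removes the MOM group, assisted by the neighbouring carbonyl, while benzyl ethers and the allyl group are stable to dilute HCl.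

Step 8
Reactants: 11 (5-allyl-2-hydroxy-3-methoxyphenyl)[3,4-bis(benzyloxy)-5-methoxyphenyl]methanone; 12 ethyl diazoacetate
Product: 16 ethyl 5-allyl-2-[3,4-bis(benzyloxy)-5-methoxyphenyl]-7-methoxybenzofuran-3-carboxylate, via diazonium adduct 13 (not isolated), via β-keto ester 14 (not isolated), via cyclic hemiketal 15 (not isolated)
Conditions: HBF4·OEt2 (0.5 equiv), CH2Cl2, 0 °C → rt, 12 (3 equiv) by syringe pump; then p-TsOH·H2O (cat.), 40 °C
Reagents that add atoms: none
Why: Proposed new method: HBF4 should protonate the ketone of 11, already polarised by the hydrogen bond from the ortho phenol, so that the diazo carbon of 12 adds and gives the β-hydroxy α-diazonium ester 13 (bond C2–C3). Ring A is then expected to shift from the carbinol carbon to the diazonium carbon as N2 leaves (semipinacol, Tiffeneau–Demjanov type), giving β-keto ester 14 with ring A on C3 (bond C3–C3a). The phenol should add to the new aryl ketone in a 5-exo-trig closure to hemiketal 15, and acid-catalysed loss of water makes the furan aromatic (bond O1–C2); the stereocentres of 13–15 are transient and none remains. The closest known reaction types are the HBF4·OEt2-promoted conversion of salicylaldehydes and ethyl diazoacetate into benzofuran-3-carboxylates and the Lewis acid-catalysed homologation of aryl ketones with diazo esters; neither has been shown on a diaryl ketone. The step needs ring A to migrate in preference to ring B and carbonyl addition to outrun O-alkylation of the phenol: the ortho hydroxyl makes ring A the better bridging group, the 4-benzyloxy group of ring B is forced out of conjugation by its two oxygen neighbours while the meta oxygens withdraw inductively, and the hydrogen-bonded phenol is a weak nucleophile. A shift of ring B would show itself at once, because that β-keto ester can only lactonise to a 3-aryl-4-hydroxycoumarin.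

Step 9
Reactants: 16 ethyl 5-allyl-2-[3,4-bis(benzyloxy)-5-methoxyphenyl]-7-methoxybenzofuran-3-carboxylate
Product: 18 ethyl 2-[3,4-bis(benzyloxy)-5-methoxyphenyl]-5-(3-hydroxypropyl)-7-methoxybenzofuran-3-carboxylate, via B-alkyl-9-BBN adduct 17 (not isolated)
Conditions: 9-BBN, THF, 0 °C → rt; then aq. NaOH, H2O2, 0 °C
Reagents that add atoms: hydrogen peroxide, OO
Why: Hydroboration with the bulky 9-BBN places boron on the terminal carbon of the allyl group and oxidation with retention gives the primary alcohol (anti-Markovnikov hydration); the ester and the tetrasubstituted furan double bond should not react.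

Step 10
Reactants: 18 ethyl 2-[3,4-bis(benzyloxy)-5-methoxyphenyl]-5-(3-hydroxypropyl)-7-methoxybenzofuran-3-carboxylate
Product: 19 3-{2-[3,4-bis(benzyloxy)-5-methoxyphenyl]-3-(hydroxymethyl)-7-methoxybenzofuran-5-yl}propan-1-ol
Conditions: i-Bu2AlH (4 equiv), CH2Cl2, −78 → 0 °C; then aq. KNaC4H4O6 (potassium sodium tartrate)
Reagents that add atoms: none
Why: i-Bu2AlH reduces the conjugated ester through the aldehyde to the primary alcohol; benzyl and methyl ethers are inert and the neutral work-up spares the acid-sensitive benzofuranylmethanol.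

Step 11
Reactants: 19 3-{2-[3,4-bis(benzyloxy)-5-methoxyphenyl]-3-(hydroxymethyl)-7-methoxybenzofuran-5-yl}propan-1-ol
Product: 20 2-[3,4-bis(benzyloxy)-5-methoxyphenyl]-5-(3-hydroxypropyl)-7-methoxybenzofuran-3-carbaldehyde
Conditions: MnO2 (activated, excess), CH2Cl2, rt
Reagents that add atoms: none
Why: MnO2 oxidises only activated (benzylic, allylic, heteroarylmethyl) alcohols, so the benzofuran-3-ylmethanol should give the aldehyde while the aliphatic primary alcohol stays.

Step 12
Reactants: 20 2-[3,4-bis(benzyloxy)-5-methoxyphenyl]-5-(3-hydroxypropyl)-7-methoxybenzofuran-3-carbaldehyde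
Product: 21 Mururin C, 2-(3,4-dihydroxy-5-methoxyphenyl)-5-(3-hydroxypropyl)-7-methoxybenzofuran-3-carbaldehyde
Conditions: H2 (1 atm), Pd/C (10 wt%), EtOAc–MeOH, rt
Reagents that add atoms: none
Why: Hydrogenolysis of the two benzyl ethers over palladium on carbon; the formyl group is a vinylogous formate deactivated by O1 and should survive at 1 atm if the reaction is stopped once both benzyl groups are gone.

Compound list

1 | eugenol (4-allyl-2-methoxyphenol) | COc1cc(CC=C)ccc1O | starting material
2 | 5-allyl-2-hydroxy-3-methoxybenzaldehyde | COc1cc(CC=C)cc(C=O)c1O | intermediate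
3 | 5-allyl-3-methoxy-2-(methoxymethoxy)benzaldehyde | COCOc1c(OC)cc(CC=C)cc1C=O | intermediate
4 | 5-bromo-2-hydroxy-3-methoxybenzaldehyde | COc1cc(Br)cc(C=O)c1O | starting material
5 | 5-bromo-2-hydroxy-3-methoxyphenyl formate | COc1cc(Br)cc(OC=O)c1O | intermediate (not isolated)
6 | 5-bromo-3-methoxybenzene-1,2-diol | COc1cc(Br)cc(O)c1O | intermediate
7 | 5-bromo-1,2-bis(benzyloxy)-3-methoxybenzene | COc1cc(Br)cc(OCc2ccccc2)c1OCc1ccccc1 | intermediate
8 | [3,4-bis(benzyloxy)-5-methoxyphenyl]lithium | [Li]c1cc(OC)c(OCc2ccccc2)c(OCc2ccccc2)c1 | intermediate (not isolated)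
9 | (5-allyl-3-methoxy-2-(methoxymethoxy)phenyl)[3,4-bis(benzyloxy)-5-methoxyphenyl]methanol, racemic | COCOc1c(OC)cc(CC=C)cc1C(O)c1cc(OC)c(OCc2ccccc2)c(OCc2ccccc2)c1 | intermediate
10 | (5-allyl-3-methoxy-2-(methoxymethoxy)phenyl)[3,4-bis(benzyloxy)-5-methoxyphenyl]methanone | COCOc1c(OC)cc(CC=C)cc1C(=O)c1cc(OC)c(OCc2ccccc2)c(OCc2ccccc2)c1 | intermediate
11 | (5-allyl-2-hydroxy-3-methoxyphenyl)[3,4-bis(benzyloxy)-5-methoxyphenyl]methanone (key-step precursor) | COc1cc(CC=C)cc(C(=O)c2cc(OC)c(OCc3ccccc3)c(OCc3ccccc3)c2)c1O | intermediate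
12 | ethyl diazoacetate | CCOC(=O)C=[N+]=[N-] | starting material
13 | ethyl 3-(5-allyl-2-hydroxy-3-methoxyphenyl)-3-[3,4-bis(benzyloxy)-5-methoxyphenyl]-2-diazonio-3-hydroxypropanoate tetrafluoroborate, mixture of diastereomers | CCOC(=O)C([N+]#N)C(O)(c1cc(CC=C)cc(OC)c1O)c1cc(OC)c(OCc2ccccc2)c(OCc2ccccc2)c1.F[B-](F)(F)F | intermediate (not isolated)
14 | ethyl 2-(5-allyl-2-hydroxy-3-methoxyphenyl)-3-[3,4-bis(benzyloxy)-5-methoxyphenyl]-3-oxopropanoate, racemic | CCOC(=O)C(c1cc(CC=C)cc(OC)c1O)C(=O)c1cc(OC)c(OCc2ccccc2)c(OCc2ccccc2)c1 | intermediate (not isolated)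
15 | ethyl 5-allyl-2-[3,4-bis(benzyloxy)-5-methoxyphenyl]-2-hydroxy-7-methoxy-2,3-dihydrobenzofuran-3-carboxylate, mixture of diastereomers | CCOC(=O)C1c2cc(CC=C)cc(OC)c2OC1(O)c1cc(OC)c(OCc2ccccc2)c(OCc2ccccc2)c1 | intermediate (not isolated)
16 | ethyl 5-allyl-2-[3,4-bis(benzyloxy)-5-methoxyphenyl]-7-methoxybenzofuran-3-carboxylate (key-step product) | CCOC(=O)c1c(-c2cc(OC)c(OCc3ccccc3)c(OCc3ccccc3)c2)oc2c(OC)cc(CC=C)cc12 | intermediate
17 | ethyl 5-[3-(9-borabicyclo[3.3.1]nonan-9-yl)propyl]-2-[3,4-bis(benzyloxy)-5-methoxyphenyl]-7-methoxybenzofuran-3-carboxylate | CCOC(=O)c1c(-c2cc(OC)c(OCc3ccccc3)c(OCc3ccccc3)c2)oc2c(OC)cc(CCCB3C4CCCC3CCC4)cc12 | intermediate (not isolated)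
18 | ethyl 2-[3,4-bis(benzyloxy)-5-methoxyphenyl]-5-(3-hydroxypropyl)-7-methoxybenzofuran-3-carboxylate | CCOC(=O)c1c(-c2cc(OC)c(OCc3ccccc3)c(OCc3ccccc3)c2)oc2c(OC)cc(CCCO)cc12 | intermediate
19 | 3-{2-[3,4-bis(benzyloxy)-5-methoxyphenyl]-3-(hydroxymethyl)-7-methoxybenzofuran-5-yl}propan-1-ol | OCc1c(-c2cc(OC)c(OCc3ccccc3)c(OCc3ccccc3)c2)oc2c(OC)cc(CCCO)cc12 | intermediate
20 | 2-[3,4-bis(benzyloxy)-5-methoxyphenyl]-5-(3-hydroxypropyl)-7-methoxybenzofuran-3-carbaldehyde | O=Cc1c(-c2cc(OC)c(OCc3ccccc3)c(OCc3ccccc3)c2)oc2c(OC)cc(CCCO)cc12 | intermediate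
21 | Mururin C, 2-(3,4-dihydroxy-5-methoxyphenyl)-5-(3-hydroxypropyl)-7-methoxybenzofuran-3-carbaldehyde | COc1cc(-c2oc3c(OC)cc(CCCO)cc3c2C=O)cc(O)c1O | target

Total step count: 12.
Longest linear sequence: 10 steps (steps 1, 2 and 5–12 from eugenol; the branch from 4 through steps 3, 4 and 5–12 is equally long).

Steps most likely to fail

1. Step 8. The hindered, electron-rich diaryl ketone may not accept the diazo ester at all, ring B may migrate in competition with ring A, or the phenol oxygen may be alkylated by the protonated diazo ester. The fallback uses known chemistry and sets out from salicylaldehyde 2, for which the acid-promoted reaction with a diazoacetate is established. Treating 2 with 12 and HBF4·OEt2 in CH2Cl2 should give, after aryl shift and ring closure, ethyl 5-allyl-2-hydroxy-7-methoxy-2,3-dihydrobenzofuran-3-carboxylate F1. Dehydration with p-TsOH in warm toluene then gives ethyl 5-allyl-7-methoxybenzofuran-3-carboxylate F2. Directed zincation at C2 with TMPZnCl·LiCl in THF gives [5-allyl-3-(ethoxycarbonyl)-7-methoxybenzofuran-2-yl]zinc chloride F3. Negishi coupling of this with bromide 7 (Pd(OAc)2, SPhos, THF, 50 °C) attaches ring B to C2 and comes back to the route at 16; compounds 3 and 9 to 11 are then not needed.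

2. Step 12. Hydrogen may also reduce the formyl group or saturate the C2–C3 bond before both benzyl ethers are cleaved. The fallback sets out again from 20 and removes the benzyl groups without a reductant: BCl3 in CH2Cl2 at −78 °C with pentamethylbenzene as scavenger for the benzyl cation, then a methanol quench. This Lewis acid dealkylation should leave the aldehyde, the furan and the methyl ethers untouched at that temperature and arrives directly at 21 with no new intermediate.

3. Step 1. The Duff reaction on an electron-rich guaiacol may stop at low conversion or give tar, and hot acid may move the allyl double bond into conjugation. The fallback sets out from 4, which already carries the formyl and hydroxyl groups in the right places. Protection with MOMCl and i-Pr2NEt gives 5-bromo-3-methoxy-2-(methoxymethoxy)benzaldehyde F4. Suzuki–Miyaura coupling of this with allylboronic acid pinacol ester (Pd(PPh3)4, CsF, THF, 65 °C) installs the allyl group and comes back to the route at 3.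

Further compounds
F1 | step 8 | ethyl 5-allyl-2-hydroxy-7-methoxy-2,3-dihydrobenzofuran-3-carboxylate (mixture of diastereomers) | CCOC(=O)C1C(O)Oc2c(OC)cc(CC=C)cc21
F2 | step 8 | ethyl 5-allyl-7-methoxybenzofuran-3-carboxylate | CCOC(=O)c1coc2c(OC)cc(CC=C)cc12
F3 | step 8 | [5-allyl-3-(ethoxycarbonyl)-7-methoxybenzofuran-2-yl]zinc chloride | CCOC(=O)c1c([Zn]Cl)oc2c(OC)cc(CC=C)cc12
F0 | step 12 | none | none
F4 | step 1 | 5-bromo-3-methoxy-2-(methoxymethoxy)benzaldehyde | COCOc1c(OC)cc(Br)cc1C=O
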